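(The readings are simulated for substances that don't exist; the scatter is artificial.)

The noon run's last reading, at 90.0 min, still has 17% of its charge free, and that remainder is the way into two further flasks.

| flask | free monomer | initiator | remark | time |
|---|---|---|---|---|
| noon | 0.12 M | 2.5 mol% | run made earlier |  |
| north-east | 0.18 M | 2.5 mol% |  | 8.0 h |
| west | 0.18 M | 8 mol% |  | 8.0 h |

noon run (percent of the free monomer charged)

| time / min | monomer in chains / % | free monomer / % |
|---|---|---|
| 25.0 | 41 | 57 |
| 50.0 | 66 | 34 |
| 80.0 | 72 | 25 |
| 90.0 | 77 | 17 |

(standard deviation of a reading: 2 percentage points)

- the average divides the monomer in chains by the number of chains begun, living and dead together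
- on the list of suspects stand: monomer in chains + living end -> free monomer + living end; free monomer + initiator -> living end + monomer in chains; free monomer + living end -> monomer in chains + living end; free monomer -> uncatalysed product
- the earlier runs do not show the number of chains; that part of a forecast is a guess
- no earlier run changes the charge of initiator; that part of a forecast is a guess

1. which of the two ends with the longer chains by the average number of monomer units in a chain (chains begun, living or dead) ("neither" if they lie within 10%) (north-east / west / neither)
2. average number of monomer units in a chain (chains begun, living or dead) at the end, north-east
3. average number of monomer units in a chain (chains begun, living or dead) at the end, west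

The average length of a chain is monomer in chains over chains begun. Each chain begins from one initiator, so if the initiator is fully consumed, which is a guess that no run tests, the length is the share of the charge in chains divided by the loading.

A living end adds free monomer at a rate proportional to [free monomer]. The suspects also include a step that returns monomer. Read as unzipping at the end, that step has a rate independent of [free monomer], and [living end] stands in both rates, so they cross at one [free monomer], whatever the number of ends. Noon's last reading gives:

[free monomer] = 0.0204 M

Taken as that crossing, this reading is the floor concentration, the equilibrium monomer concentration. It carries the scatter and may stand high, since the noon run may still have been falling.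

Noon's first two readings give a pseudo-first-order constant of 0.0207 min⁻¹. Scaled to the ends of north-east, this gives a time constant of 32.3 min, far shorter than the 8.0 h allowed. West has more ends, so both flasks are reckoned to reach the floor:

share in chains = ([free monomer] charged − floor) / [free monomer] charged = 88.7%

north-east: share / 2.5 mol% = 35.5

west: share / 8 mol% = 11.1

North-east is therefore reckoned longer than west, well outside the 10% margin.

The forecast names north-east, at 38 against 12.2, both higher than this reckoning, and says of the uncatalysed loss and the equilibrium level it suspects: “Together these trim a few percent”.

The flask gives north-east as the longer, at 35.2 against 11.0.

    monomer in chains + living end → free monomer + living end, rate k1*[living end] as long as [monomer in chains] is above zero (k = 0.180 min⁻¹)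
    free monomer + initiator → living end + monomer in chains (k = 5.10 M⁻¹ min⁻¹)
    free monomer + living end → monomer in chains + living end, rate k3*[living end]*[free monomer] (k = 9.60 M⁻¹ min⁻¹)
    free monomer → uncatalysed product (k = 2.40 × 10⁻⁴ min⁻¹)

North-east and west differ in [living end], 0.00450 M against 0.0144 M, yet at 8.00 h they hold 10.4% and 10.4% of their charge as free monomer. The neighbour is west with 3.2 mol% of initiator in place of 8 mol%. The floor of 0.0204 M on its charge of 0.18 M again leaves a share of 88.7%, and over 3.2 mol% that reckons to a length of 27.7. The neighbour ends with 10.4% free monomer, 88.0% in chains, 0% of its initiator left and an average length of 27.5.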